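The route rests on cutting the C(sp2)–C(sp3) bond between C3 of ring B (the meta-disubstituted phenoxy ring) and the adjoining CH2 of the ethano bridge to ring C (the phenol ring). This bridge is a bare CH2–CH2 unit, so it maps onto a vinyl group on ring C. In one operation, anti-Markovnikov hydroboration with 9-BBN and intramolecular B-alkyl Suzuki–Miyaura coupling with a chloride at C3 of ring B close the 18-membered ring. The same operation delivers the bridge at its final oxidation level. The precursor is the open chain of all four rings, assembled by an intermolecular B-alkyl Suzuki coupling at a ring D iodide that leaves the ring B chloride untouched.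

Key step: step 6

Ring labels: A = 1,2,3-trisubstituted ring (OMe, O-aryl, CH2); B = meta-disubstituted ring (O, CH2); C = phenol ring (CH2 at C1, O-aryl at C3, OH at C4); D = para-disubstituted ring (O, CH2).
Remark: the target has no stereocentre, and the 18-membered ring is assumed to be conformationally mobile at room temperature, so no stereochemical element has to be controlled.

Step 1
Reactants: 1 2-fluoro-3-methoxybenzaldehyde; 2 3-chlorophenol
Product: 3 2-(3-chlorophenoxy)-3-methoxybenzaldehyde
Conditions: K2CO3 (1.5 equiv), DMF, 120 °C
Reagents that add atoms: none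
Why: Nucleophilic aromatic substitution by addition–elimination should work because the ortho formyl group stabilises the Meisenheimer adduct and fluoride is the fastest leaving group, whereas the unactivated C–Cl bond of 2 cannot react.

Step 2
Reactants: 3 2-(3-chlorophenoxy)-3-methoxybenzaldehyde
Product: 4 2-(3-chlorophenoxy)-1-ethenyl-3-methoxybenzene
Conditions: Ph3PCH3Br (1.3 equiv), KOtBu (1.25 equiv), THF, 0 °C to rt
Reagents that add atoms: methyltriphenylphosphonium bromide, C[P+](c1ccccc1)(c1ccccc1)c1ccccc1.[Br-]
Why: Wittig methylenation of a non-enolisable aryl aldehyde with the unstabilised ylide is reliable, and the diaryl ether, the methyl ether and the aryl chloride are inert to it.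

Step 3
Reactants: 5 4-(benzyloxy)-3-hydroxybenzaldehyde; 6 4-iodophenylboronic acid
Product: 7 4-(benzyloxy)-3-(4-iodophenoxy)benzaldehyde
Conditions: Cu(OAc)2 (20 mol %), pyridine (3 equiv), 4 Å molecular sieves, O2 (1 atm), CH2Cl2, rt
Reagents that add atoms: none
Why: Chan–Lam oxidative C–O coupling joins the phenol oxygen to the boron-bearing carbon at room temperature through a copper aryl phenoxide, and under these conditions the C–I bond, the aldehyde and the benzyl ether should stay untouched.

Step 4
Reactants: 7 4-(benzyloxy)-3-(4-iodophenoxy)benzaldehyde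
Product: 8 1-(benzyloxy)-4-ethenyl-2-(4-iodophenoxy)benzene
Conditions: Ph3PCH3Br (1.3 equiv), KOtBu (1.25 equiv), THF, 0 °C to rt
Reagents that add atoms: methyltriphenylphosphonium bromide, C[P+](c1ccccc1)(c1ccccc1)c1ccccc1.[Br-]
Why: Wittig methylenation as in step 2 should work because the preformed ylide neither exchanges with nor substitutes the aryl iodide.

Step 5
Reactants: 4 2-(3-chlorophenoxy)-1-ethenyl-3-methoxybenzene; 8 1-(benzyloxy)-4-ethenyl-2-(4-iodophenoxy)benzene
Product: 10 1-(benzyloxy)-2-(4-{2-[2-(3-chlorophenoxy)-3-methoxyphenyl]ethyl}phenoxy)-4-ethenylbenzene, via B-alkyl-9-BBN borane 9 (not isolated)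
Conditions: 4 (1.2 equiv), 9-BBN (1.15 equiv), THF, rt to 50 °C; then aq Cs2CO3 (3 equiv); then 8 (1.0 equiv), PdCl2(dppf) (5 mol %), Ph3As (5 mol %), DMF/THF, rt
Reagents that add atoms: 9-borabicyclo[3.3.1]nonane (9-BBN), B1C2CCCC1CCC2 (its boryl group stays only in 9; product 10 keeps one hydrogen from it)
Why: Anti-Markovnikov hydroboration of the styrene followed by intermolecular B-alkyl Suzuki–Miyaura coupling should be selective because PdCl2(dppf) at room temperature inserts into C–I but not into C–Cl, and because all B–H is consumed or quenched by the aqueous base before 8 is added, so that its vinyl group survives.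

Step 6
Reactants: 10 1-(benzyloxy)-2-(4-{2-[2-(3-chlorophenoxy)-3-methoxyphenyl]ethyl}phenoxy)-4-ethenylbenzene
Product: 12 O-benzyl ether of the target macrocycle, via B-alkyl-9-BBN borane 11 (not isolated)
Conditions: 9-BBN (1.5 equiv), THF, rt to 50 °C; water quench; then syringe-pump addition (12 h) to Pd(OAc)2 (10 mol %), SPhos (2-dicyclohexylphosphino-2',6'-dimethoxybiphenyl, 20 mol %), K3PO4 (3 equiv), THF/H2O, 65 °C, final concentration about 1 mM
Reagents that add atoms: 9-borabicyclo[3.3.1]nonane (9-BBN), B1C2CCCC1CCC2 (its boryl group stays only in 11; product 12 keeps one hydrogen from it)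
Why: 9-BBN adds to the ring C vinyl group with boron at the terminal carbon (anti-Markovnikov hydroboration of a styrene), so the carbon that becomes the CH2 next to ring B carries the only transferable primary B–C bond. Zerovalent palladium bearing SPhos inserts into the single C–Cl bond at C3 of ring B, the base-activated borate transmetalates within the same molecule, and reductive elimination forms the C(sp2)–C(sp3) bond; the closest known reaction type is the B-alkyl Suzuki–Miyaura macrocyclisation used for cyclophanes and macrolides. The 18-membered ring closes end to end by ring-contracting reductive elimination from a 19-membered aryl(alkyl)palladacycle, and no exo or endo alternative exists because each terminus offers one reactive atom. No stereocentre is formed. The step needs ring closure over oligomerisation and C–C reductive elimination over beta-hydride elimination: the first is secured by pseudo-high dilution and by the two diaryl ether hinges and the ortho-disposed substituents of ring A, which fold the chain, and the second by the bulky electron-rich biaryl phosphine. The flexible sp3 chain spares the closing transition state the strain that a rigid alkene or alkyne bridge would add.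

Step 7
Reactants: 12 O-benzyl ether of the target macrocycle
Product: 13 target macrocyclic bis(bibenzyl) CNP0309263.0
Conditions: H2 (1 atm), Pd/C (10 wt % palladium on carbon), EtOAc/MeOH, rt
Reagents that add atoms: none
Why: Catalytic hydrogenolysis cleaves only the benzylic C–O bond, since the diaryl ethers, the methyl ether and the saturated bridges are inert under one atmosphere of hydrogen at room temperature.

Compound list
1 | 2-fluoro-3-methoxybenzaldehyde | COc1cccc(C=O)c1F | starting material
2 | 3-chlorophenol | Oc1cccc(Cl)c1 | starting material
3 | 2-(3-chlorophenoxy)-3-methoxybenzaldehyde | COc1cccc(C=O)c1Oc1cccc(Cl)c1 | intermediate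
4 | 2-(3-chlorophenoxy)-1-ethenyl-3-methoxybenzene | COc1cccc(C=C)c1Oc1cccc(Cl)c1 | intermediate
5 | 4-(benzyloxy)-3-hydroxybenzaldehyde | O=Cc1ccc(OCc2ccccc2)c(O)c1 | starting material
6 | 4-iodophenylboronic acid | OB(O)c1ccc(I)cc1 | starting material
7 | 4-(benzyloxy)-3-(4-iodophenoxy)benzaldehyde | O=Cc1ccc(OCc2ccccc2)c(Oc2ccc(I)cc2)c1 | intermediate
8 | 1-(benzyloxy)-4-ethenyl-2-(4-iodophenoxy)benzene | C=Cc1ccc(OCc2ccccc2)c(Oc2ccc(I)cc2)c1 | intermediate
9 | 9-{2-[2-(3-chlorophenoxy)-3-methoxyphenyl]ethyl}-9-borabicyclo[3.3.1]nonane (not isolated) | COc1cccc(CCB2C3CCCC2CCC3)c1Oc1cccc(Cl)c1 | intermediate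
10 | 1-(benzyloxy)-2-(4-{2-[2-(3-chlorophenoxy)-3-methoxyphenyl]ethyl}phenoxy)-4-ethenylbenzene (open chain: ring B chloride, ring C vinyl) | COc1cccc(CCc2ccc(Oc3cc(C=C)ccc3OCc3ccccc3)cc2)c1Oc1cccc(Cl)c1 | intermediate
11 | 9-{2-[4-(benzyloxy)-3-(4-{2-[2-(3-chlorophenoxy)-3-methoxyphenyl]ethyl}phenoxy)phenyl]ethyl}-9-borabicyclo[3.3.1]nonane (not isolated) | COc1cccc(CCc2ccc(Oc3cc(CCB4C5CCCC4CCC5)ccc3OCc3ccccc3)cc2)c1Oc1cccc(Cl)c1 | intermediate
12 | O-benzyl ether of the target: 18-membered ring A–O–B–CH2CH2–C–O–D–CH2CH2–A with OMe on ring A and OBn at C4 of ring C | COc1cccc2c1Oc1cccc(c1)CCc1ccc(OCc3ccccc3)c(c1)Oc1ccc(cc1)CC2 | intermediate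
13 | target macrocyclic bis(bibenzyl) CNP0309263.0 (OMe on ring A, free OH at C4 of ring C) | COc1cccc2c1Oc1cccc(c1)CCc1ccc(O)c(c1)Oc1ccc(cc1)CC2 | target

Total step count: 7. Longest linear sequence: 5 steps (1, 2, 5, 6, 7 or 3, 4, 5, 6, 7).

Steps most likely to fail

Step 6. Three processes threaten this step:
- Oligomerisation may outrun ring closure.
- Oxidative addition into the C–Cl bond may be slow at high dilution.
- Beta-hydride elimination or protodeboronation may consume the borane.

The fallback sets out from 10 and makes the same bond without boron. An intramolecular Mizoroki–Heck reaction (Pd2(dba)3, P(t-Bu)3, Cs2CO3, dioxane, 110 °C, high dilution) adds the ring B arylpalladium species to the terminal vinyl carbon in the endo mode. This should give the macrocyclic (E)-stilbene benzyl ether F1. Hydrogenation over Pd/C (H2, EtOAc/MeOH, rt) should then saturate the alkene and remove the benzyl group in one operation. The fallback comes back to the route at 13.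

Step 5. The free vinyl group of 8 may be lost in two ways:
- Heck-type arylation by the aryl iodide of a second molecule.
- Stray hydroboration by residual B–H, which leads to oligomerisation.

The fallback sets out from aldehyde 7 and borane 9 (made from 4 as before) and keeps the ring C carbon as a formyl group during the coupling. B-alkyl Suzuki–Miyaura coupling at room temperature (PdCl2(dppf), Cs2CO3, DMF/THF/H2O) should give the open-chain aldehyde 4-(benzyloxy)-3-(4-{2-[2-(3-chlorophenoxy)-3-methoxyphenyl]ethyl}phenoxy)benzaldehyde F2. Wittig methylenation of F2 (Ph3PCH3Br, KOtBu, THF) then installs the vinyl group. The fallback comes back to the route at 10.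

Step 3. Protodeboronation, homocoupling or oxidation of the boronic acid may outpace C–O bond formation, and catalyst turnover under O2 may stall. The fallback sets out from 5 and replaces the oxidative coupling by an Ullmann-type O-arylation with an aryl halide electrophile. The conditions are 1,4-diiodobenzene (4 equiv, the excess suppresses double arylation), CuI, picolinic acid, K3PO4, DMSO, 90 °C. It comes back to the route directly at 7 and makes no compound outside the list (F0).

Further compounds
F1 | step 6 | macrocyclic (E)-stilbene benzyl ether (E alkene between ring B and ring C, otherwise as 12) | COc1cccc2c1Oc1cccc(c1)/C=C/c1ccc(OCc3ccccc3)c(c1)Oc1ccc(cc1)CC2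
F2 | step 5 | 4-(benzyloxy)-3-(4-{2-[2-(3-chlorophenoxy)-3-methoxyphenyl]ethyl}phenoxy)benzaldehyde | COc1cccc(CCc2ccc(Oc3cc(C=O)ccc3OCc3ccccc3)cc2)c1Oc1cccc(Cl)c1
F0 | step 3 | none | none
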